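The easy step was the feed: by 5.00 h the steady dosing had put in 50.0% of the electrophile, the two earlier runs showed 34.7% on average, and so 15.3% had reacted.

| setting | dusk | noon | larch | oak |
|---|---|---|---|---|
| electrophile | 20 mM (fed, over 10 h) | 20 mM (fed, over 10 h) | 20 mM (fed, over 10 h) | 20 mM (fed, over 10 h) |
| free base | 27 mM | 45 mM | 24.0 mM | 31.0 mM |
| gas | 1.5 mM (held) | 1.5 mM (held) | 1.5 mM (held) | 1.5 mM (held) |
| remark | run made earlier | run made earlier |  |  |
| time |  |  | 10 h | 10 h |

| run | time / h | electrophile / % | target / % |
|---|---|---|---|
| dusk | 0.833 | 8.6 | 2.2 |
| dusk | 1.50 | 13.2 | 0 |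
| dusk | 2.50 | 21.2 | 3.4 |
| dusk | 3.00 | 24.4 | 4.0 |
| dusk | 4.00 | 27.8 | 7.3 |
| dusk | 5.00 | 34.5 | 9.3 |
| noon | 0.417 | 4.6 | 0 |
| noon | 0.667 | 6.7 | 0 |
| noon | 1.00 | 8.8 | 0.5 |
| noon | 2.00 | 17.9 | 1.5 |
| noon | 3.00 | 26.2 | 6.0 |
| noon | 5.00 | 34.9 | 8.7 |

(each reading ± 1 percentage point)

- the numbers in the tables scatter with a standard deviation of 1 percentage point
- at the start none of the gas is in solution
- percentages count the whole charge, also what has not yet gone in

* part of the electrophile that has reacted at the end, larch
* part of the electrophile that has reacted at the end, oak
* what raising the concentration of free base from its lowest to its highest value here does to the part of the electrophile that has reacted (changes below 5 percentage points count as none) (no change / it rises / it falls)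

I reckoned with two times. One was the dosing time 10 h. The other was my holding time, the mean stay of electrophile in the flask before it reacts, taken as the area under the electrophile curve divided by the share lost. I treated the loss as pseudo-first-order. Averaging the runs at 3.00 h gave 25.3%, straight lines from zero through the two averages gave an area up to 5.00 h of 0.979 h, and the holding time came to 6.40 h, shorter than the dosing time. Their ratio, 1.56, then gave my estimate: 50.6% unreacted at the end of dosing, so 49.4% reacted.

Free base did not visibly enter: at 27 mM and 45 mM the electrophile at 5.00 h differed by 0.4 percentage points, inside the scatter. Larch lay below both runs, but the 9.88 mM I reckoned as reacted stood under its 24.0 mM of free base. I therefore committed to 49.4% for larch and oak alike. The reading worth watching was electrophile at 5.00 h.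

The forecast, built on the same form, called the reaction “apparently zero order in base” and gave 49% for larch, 50% for oak, and no change.

Larch gave 48.6% and oak 48.9%, with no change: the change was 0.32 points.

    electrophile + nucleophile → acid set free + target (k = 270 M⁻¹ h⁻¹)
    nucleophile + acid set free ⇌ protonated nucleophile, settled at all times (K = 12000 M⁻¹)
    acid set free + free base ⇌ salt of the base (K = 2.70 × 10⁶ M⁻¹, k = 100 M⁻¹ h⁻¹)
    acid set free + free base ⇌ idle adduct, settled at all times (K = 43.0 M⁻¹)
    2 electrophile → self-condensation product (k = 4.60 M⁻¹ h⁻¹)
    gas ⇌ nucleophile, rate k6*(csat - [nucleophile]) (kL = 0.520 h⁻¹)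

In my pseudo-first-order reckoning the ratio has no charge in it, so for a neighbour of larch charged with 34 mM of electrophile it again said 49.4%; that neighbour gave 53.1%. Part of why larch stood at 48.6% was the drawn-out feed taken with the time given. Without the drawn-out feed larch reached 78.4%, and left ten times as long it reached 100%.

The data come from a simulation for substances that don't exist; noise was put on by code.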